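The numbers were chosen freely; the rest is arithmetic.

In Monday's closed flask two sums stayed constant: [reagent] + [dormant form] + [intermediate B] + [target] at the reagent charge, and [substrate] + [intermediate A] + [intermediate B] + [target] + 2·[side product] at the substrate charge.

    substrate ⇌ intermediate A (K1 = 1.0, k1 = 0.11 s⁻¹)
    substrate + reagent → target (k2 = 0.46 L mol⁻¹ s⁻¹)
    substrate + reagent ⇌ intermediate B (K3 = 51 L mol⁻¹, k3 = 0.33 L mol⁻¹ s⁻¹)
    substrate + intermediate A → side product (k4 = 0.13 L mol⁻¹ s⁻¹)
    reagent ⇌ dormant form (K5 = 48, k5 = 0.020 s⁻¹)

in all of them: substrate 45 mM
- Monday's: reagent 27.0 mM; time 15 min; everything together in a closed stirred flask, run for 15 min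
- Friday's: reagent 27.0 mM (fed, over 7.50 min); time 15 min; all but reagent at the start; reagent goes in evenly over 7.50 min, the run ends at 15 min
- Sunday's: reagent 27.0 mM; a single well-mixed tank run continuously and read at steady state, 15 min in it on average
- Saturday's: reagent 27.0 mM; a single well-mixed tank run continuously and read at steady state, 150 min in it on average

- percentages count the substrate that a species holds: one side product counts as two
- the stated concentrations are those of everything mixed, before any reaction; amounts are the same in each set-up
- the feed brings no volume worth counting
- run time (Monday's): 15 min

1. the set-up with the highest share of target in all that became target or side product, at the outlet or at the end ("none" if the first two lie within 2 percentage points) (Monday's / Friday's / Sunday's / Saturday's / none)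
2. share of target in all that became target or side product, at the outlet or at the end, Monday's
3. share of target in all that became target or side product, at the outlet or at the end, Friday's
4. share of target in all that became target or side product, at the outlet or at the end, Sunday's
5. share of target in all that became target or side product, at the outlet or at the end, Saturday's

I reckoned Monday's down the ladder of rates, fastest first. Substrate's forward half-life in step 1 is 0.11 min, shorter than the 2.0 min half-life of intermediate A in step 4 at Monday's charge, so I took [intermediate A] = 1.0·[substrate], with about 22.5 mM each at the opening. Two rate laws then became one rule, with the selectivity factor σ = 0.46 L mol⁻¹ s⁻¹ / (2·0.13 L mol⁻¹ s⁻¹·1.0) = 1.77, the substrate going to target per substrate going to side product at equal [reagent] and [substrate]: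

target formed : substrate into side product = σ·[reagent]/[substrate]

At the first instant of Monday's, with the whole reagent charge still free, this ratio gave a share of 68.0 %.

The next rung was free reagent, whose lifetime against the forward steps to target, intermediate B and dormant form I put at about 26.5 s at the opening of Monday's, less than the 2.0 min half-life in step 4. I therefore treated the opening as a burst and estimated:

target 7.40 mM; substrate into side product 3.48 mM

For the late end of Monday's I took dormant form to outweigh intermediate B as a store of reagent, since 48 is far above 2.3, the equilibrium constant of step 3 times [substrate] at the start, and I expected [substrate] to fall from there. I therefore put free reagent near 0.400 mM, while step 4 took [substrate] + [intermediate A] down: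

from 34.1 mM to 11.4 mM

Integrating the rule over that fall joined the two ends:

late target = 2·σ·[reagent]·ln(start/end) = 1.55 mM

share = 26.6 %

My hand went no further than Monday's. The forecast, which said of Monday's that “stepwise hand integration gives a fast early burst”, gave 27.3 % for Monday's, 18.7 % for Friday's, 22.1 % for Sunday's and 19.8 % for Saturday's, with Monday's best.

The simulation gave 27.4 % for Monday's, 18.8 % for Friday's, 22.1 % for Sunday's and 19.8 % for Saturday's, so Monday's came highest, and Monday's stood above my 26.6 %. Monday's target ended at 20.2 % of the substrate charged, or 9.10 mM. Turned into target per substrate in side product and divided by σ, Monday's share means a [reagent]/[substrate] of 0.213, averaged over the side product formed. In Saturday's steady tank the same step gives 0.139, and with substrate read at 3.61 mM that puts free reagent at 0.503 mM.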